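**The question.** How long did the chains in this flask grow, and did they pass the wanted length? Free monomer was fed in slowly, while initiator, transfer agent and protic impurity stood in the flask from the start.

free monomer 0.25 M (fed, over 25 h); transfer agent 7.50 mM; protic impurity 0.125 M; initiator 1 mol%; time 2.5 d

    free monomer + initiator → living end + monomer in chains (k1 = 0.764 M⁻¹ h⁻¹)
    free monomer + living end → monomer in chains + living end, rate k2*[living end]*[free monomer] (k2 = 19.7 M⁻¹ h⁻¹)
    living end + transfer agent → dead chain (k3 = 16.6 M⁻¹ h⁻¹)
    protic impurity + free monomer → quenched substrate (k4 = 0.0651 M⁻¹ h⁻¹)

- whether the average number of monomer units in a chain (chains begun, living or dead) reaches 20 by 2.5 d (yes / no)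
- average number of monomer units in a chain (chains begun, living or dead) at 2.5 d

- the average divides the monomer in chains by the number of chains begun, living and dead together
- run time (flask): 2.5 d

**First way.** At any moment a living end could do one of two things: take free monomer, at its growth constant times c(free monomer), or meet transfer agent and die, at its transfer constant times c(transfer agent). The first rate over the second counts the units a living end adds before it dies, the kinetic chain length. Taken at the whole charges, this quotient is the chain ratio, and I got 39.6. I held transfer agent at its charge, which is 3.00 times the initiator charge.

**Second way.** I then followed the median chain. Initiator met free monomer rising along the feed, so I reckoned that half of it had reacted by 13.5 h. With transfer agent at its charge, a living end lasted about 8.03 h on average, which in my reckoning brought the median chain to 21.5 h. By then the feed was 86.0% done. Protic impurity, acting as a pseudo-first-order drain on free monomer, had also taken its part. Together these gave me an estimate of 78.8% of the charge as free monomer, a generous figure, since I read it at the end of that life and ignored monomer in chains.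

**Which cheats.** The first way cheats, because in my reckoning the median chain died before the feed ended, at a lower c(free monomer) than the charge. My committed length was therefore 31.2, above 20, so my answer on reaching it was yes.

**The forecast.** The forecast said yes and 29, reckoning that “propagation adds about 70 mM”.

**The flask.** This flask gave yes and 28.5, passing 20 at 1.20 d. With the amounts actually standing, the chain ratio was 37.9 at 1.04 d and 30.0 at 2.50 d. For a second flask with half the transfer agent and all other amounts as they are, twice my reckoned length, with my free monomer share held as it was, gives 62.4, and that flask ended lower, at 48.8.

The constants used here are made up; what happens was integrated by code.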